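Line up the lifetimes of the catalyst's forms before you reckon any yield.

| setting | south | east | south-west | north |
|---|---|---|---|---|
| starting material | 0.89 M | 0.89 M | 0.89 M | 0.89 M |
| second substrate | 0.890 M | 0.890 M | 0.890 M | 0.890 M |
| reagent | 0.534 M | 0.534 M | 0.534 M | 0.534 M |
| precatalyst | 63 mM | 63 mM | 63 mM | 63 mM |
| time | 15 h | 15 h | 15 h | 15 h |
| remark | at 110 °C until 8.0 h, from then on at 150 °C |  |  |  |
| temperature |  | 130 °C | 150 °C | 110 °C |

    precatalyst → free catalyst (k1 = 0.360 h⁻¹, Ea1 = 112 kJ mol⁻¹)
    second substrate + free catalyst ⇌ catalyst intermediate B (K2 = 4.4 M⁻¹, k2 = 9.07 M⁻¹ h⁻¹, Ea2 = 77.0 kJ mol⁻¹, ΔH2 = −1.00 kJ mol⁻¹)
    reagent + catalyst intermediate A → free catalyst + target (k3 = 6.59 M⁻¹ h⁻¹, Ea3 = 85.0 kJ mol⁻¹)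
    2 reagent → homo dimer (k4 = 0.178 M⁻¹ h⁻¹, Ea4 = 95.0 kJ mol⁻¹)
    starting material + free catalyst ⇌ catalyst intermediate A (K5 = 130 M⁻¹, k5 = 4.68 M⁻¹ h⁻¹, Ea5 = 88.0 kJ mol⁻¹, ΔH5 = −67.0 kJ mol⁻¹)
    reagent + catalyst intermediate B → free catalyst + second product (k6 = 23.6 M⁻¹ h⁻¹, Ea6 = 96.0 kJ mol⁻¹)
    (constants at 110 °C)

- a step written with two of one species runs at k times the square of its concentration and takes two of it each time
- the list of constants is for 110 °C, to be carried to other temperatures by the activation energies and enthalpies

1. the best flask by amount of target, in percent of the starting material charged; "all alike" if 1.5 percentage points covers them all (south / east / south-west / north / all alike)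
2. amount of target at the end, in percent of the starting material charged, south
3. amount of target at the end, in percent of the starting material charged, east
4. amount of target at the end, in percent of the starting material charged, south-west
5. amount of target at the end, in percent of the starting material charged, north

**Fast rung.** Start at 110 °C with reagent at its charge. Catalyst intermediate B lives 0.0793 h against reagent and catalyst intermediate A lives 0.284 h. Falling apart takes them 0.485 h and 27.8 h. With reagent at its charge, both forms go on to product faster than they fall back, so for a first reckoning count the captures of free catalyst and set the falling back aside.

**Capture ratio.** Define ρ, 0.516, the capture ratio: the rate at which starting material takes free catalyst, divided by the rate at which second substrate takes it. This is the selectivity factor of the two rounds. Suppose, for this reckoning, that each capture ends in one product; target then gets the share ρ/(1+ρ), or 34.0%, of the reagent that passes through the catalyst, a share reckoned with both charges whole.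

**Middle rung.** Catalyst intermediate A is the slower form to use up, so take it as the resting state and place the catalyst charge there. Reagent then flows into target in proportion to that charge, and into second product by the factor 1/ρ on top, which gives a reagent lifetime of 0.820 h. That is the lifetime with the catalyst already released, and the precatalyst takes 2.78 h to release it, longer than the reagent needs.

**Slow rung.** The first half-life of reagent towards homo dimer is 5.26 h, longer than the catalytic lifetime. Dimer therefore takes the smaller part, and the catalytic part of the reagent is tD/(tD+tC), where tD is this half-life and tC the catalytic lifetime. Reagent is the limiting reagent, and the run of 15 h is longer than these times.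

**My reckoning.** Multiply the charge of reagent by the catalytic part and by the target share. For north this gives 17.7% of the starting material charged. Now heat the flask. Capture by starting material has the larger activation energy, so from the coldest flask to the hottest ρ rises by a factor of 1.39, and the reckoned target share goes to 41.7%. My reckoning therefore puts south-west ahead of north.

**The result.** The forecast gave 18.6% for south, 19.8% for east, 20.8% for south-west and 18.5% for north, chose south-west, and held that “Heat activates the precatalyst almost at once”. The simulation gives 16.8%, 17.1%, 16.4% and 17.1% in that order, so the verdict is all alike, with a spread of 0.70 percentage points, less than the margin of 1.5 points. South-west stands below north, against my reckoning.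

**Opposed captures.** Heat speeds both captures, and their pulls on target oppose each other, which is a part of what temperature does. With temperature kept off capture by starting material, south-west ends 15 points below north. Kept off capture by second substrate, it ends 12 points above north, while the real gap is 0.63 points. Capture by second substrate, both ways, takes a part of the target: without it south-west reaches 35.4% in place of 16.4%. Take the square root of the lift for east, which lies midway in temperature, and ρ there is 0.607; the neighbour of east with 2.2 M of second substrate has 0.246, and its target is 9.14% against 17.1%.

The numbers stand for no real mixture, and the outcome is calculated.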